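**Strategy.** The carbocycle of the tetralin (C1 bears the aryl group, C2 the acyloxymethyl arm, C3 the hydroxymethyl arm) is closed last, by acid isomerisation of a 2-aryl-tetrahydrofuran. The ring oxygen joins C1, a p-hydroxybenzylic carbon, to the carbon of the C3 hydroxymethyl group. Ionisation of the C1–O bond therefore frees the C3–CH2OH, makes the C1 cation and lets the aromatic carbon C8a, para to the C6 methoxy group, form the C1–C8a bond, with C1 set trans to C2. The precursor, a lariciresinol-type ether whose only alcohol already carries the p-coumarate, comes from a twofold-symmetric (R,R)-diol made by auxiliary-controlled oxidative enolate dimerisation and desymmetrised by one oxidative cycloetherification.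

Key step: step 6

Remark: the benzylic configuration of the tetrahydrofurans 8 and 10 is drawn as the expected 2,3-trans isomer; this center is erased in step 6, so either epimer serves.

**Step 1**
Reactants: 1 3-(4-hydroxy-3-methoxyphenyl)propanoic acid (dihydroferulic acid); 2 (S)-4-isopropyl-1,3-oxazolidin-2-one
Product: 4 (S)-4-isopropyl-3-{3-[3-methoxy-4-(pivaloyloxy)phenyl]propanoyl}-1,3-oxazolidin-2-one, via mixed pivalic anhydride 3 (not isolated)
Conditions: PivCl (2.3 equiv), Et3N, THF, 0 °C; then LiCl, 2, rt
Reagents that add atoms: pivaloyl chloride, CC(C)(C)C(=O)Cl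
Why: Pivaloyl chloride should turn the acid into the mixed anhydride and the phenol into its hindered pivalate, and the LiCl/Et3N-activated oxazolidinone is then acylated at the less hindered carbonyl of the anhydride (mixed-anhydride N-acylation of an oxazolidinone auxiliary); no stereocenter is formed.

**Step 2**
Reactants: 4 (S)-4-isopropyl-3-{3-[3-methoxy-4-(pivaloyloxy)phenyl]propanoyl}-1,3-oxazolidin-2-one (two molecules)
Product: 5 (4S,4'S)-3,3'-{(2R,3R)-2,3-bis[3-methoxy-4-(pivaloyloxy)benzyl]butanedioyl}bis(4-isopropyl-1,3-oxazolidin-2-one)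
Conditions: LDA, THF, −78 °C; then TiCl4, −78 °C → rt
Reagents that add atoms: none
Why: Oxidative enolate homocoupling: the chelated Z-enolate is transferred to titanium(IV) and oxidised by one electron, and each new C–C bond should form on the enolate face anti to the isopropyl group, so that both new α-centers are R and the twofold-symmetric (R,R)-dimer should prevail over the (R,S) isomer, which is removed by chromatography or crystallisation.

**Step 3**
Reactants: 5 (R,R)-bis-imide
Product: 6 (2R,3R)-2,3-bis(4-hydroxy-3-methoxybenzyl)butane-1,4-diol ((−)-secoisolariciresinol)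
Conditions: LiAlH4, THF, 0 °C → rt; aq. Rochelle salt work-up
Reagents that add atoms: none
Why: Hydride reduction should cleave both N-acyl oxazolidinones to primary alcohols and both aryl pivalates to phenols in one operation, without enolisation of the two α-stereocenters.

**Step 4**
Reactants: 6 (−)-secoisolariciresinol
Product: 8 (+)-lariciresinol, (2S,3R,4R)-2-(4-hydroxy-3-methoxyphenyl)-4-(4-hydroxy-3-methoxybenzyl)-3-(hydroxymethyl)tetrahydrofuran, via quinone methide 7 (not isolated)
Conditions: DDQ (1.0 equiv, slow addition), 1,4-dioxane, rt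
Reagents that add atoms: none
Why: DDQ should dehydrogenate one p-alkylguaiacol unit to the p-quinone methide, which the δ-hydroxyl traps by 5-exo-trig 1,6-addition (oxidative cycloetherification) to the 2,3-trans ether; the two halves of 6 are homotopic, so either benzylic site gives the same product and the hydroxymethyl left free is necessarily the one beside the new benzylic C–O carbon.

**Step 5**
Reactants: 8 (+)-lariciresinol; 9 (E)-p-coumaric acid
Product: 10 [(2S,3R,4R)-2-(4-hydroxy-3-methoxyphenyl)-4-(4-hydroxy-3-methoxybenzyl)tetrahydrofuran-3-yl]methyl (E)-3-(4-hydroxyphenyl)prop-2-enoate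
Conditions: PPh3, DIAD, THF, 0 °C → rt, exclusion of light
Reagents that add atoms: none
Why: Mitsunobu esterification: the only aliphatic alcohol is activated as its alkoxyphosphonium ion and displaced by the carboxylate, the one partner acidic enough to act as pronucleophile, so the three phenols should stay free; the reacting carbon is a CH2 group and no stereocenter is touched.

**Step 6**
Reactants: 10 lariciresinol-type p-coumarate
Product: 12 [(1S,2R,3R)-7-hydroxy-1-(4-hydroxy-3-methoxyphenyl)-3-(hydroxymethyl)-6-methoxy-1,2,3,4-tetrahydronaphthalen-2-yl]methyl (E)-3-(4-hydroxyphenyl)prop-2-enoate (target), via ring-opened quinone methide 11 (not isolated)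
Conditions: TFA (5 equiv), CH2Cl2/HFIP, 0 °C → rt; aq. NaHCO3 work-up
Reagents that add atoms: none
Why: Acid protonates the ring oxygen and the C–O bond at the p-hydroxybenzylic carbon ionises to the O-protonated form of quinone methide 11, which releases the C3 hydroxymethyl group; the guaiacyl ring tethered through C4 then attacks this carbon with its position para to the methoxy group and rearomatises. The closest known reaction type is the acid isomerisation of 2-aryl-tetrahydrofuran lignans to aryltetralins, an intramolecular Friedel–Crafts alkylation by a benzylic cation. The carbocycle closes in a 6-exo-trig mode with respect to the exocyclic C=C of the quinone methide (6-endo with respect to the attacking arene) through a half-chair transition state. The new stereocenter C1 is controlled by the existing C2 and C3 centers: the aryl group takes the pseudo-equatorial position trans to the C2 acyloxymethyl arm, and reversible ionisation lets both benzylic epimers of 10 converge on the same cation. The step needs attack at the ring carbon para to OMe (the other ortho position, between CH2 and OMe, is hindered) and survival of the cinnamate ester, which anhydrous acid at low temperature and the irreversible C–C bond formation should secure.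

**Compound list**
1 | 3-(4-hydroxy-3-methoxyphenyl)propanoic acid (dihydroferulic acid) | COc1cc(CCC(=O)O)ccc1O | starting material
2 | (S)-4-isopropyl-1,3-oxazolidin-2-one | CC(C)[C@H]1COC(=O)N1 | starting material
3 | 3-[3-methoxy-4-(pivaloyloxy)phenyl]propanoic pivalic anhydride | COc1cc(CCC(=O)OC(=O)C(C)(C)C)ccc1OC(=O)C(C)(C)C | intermediate
4 | (S)-4-isopropyl-3-{3-[3-methoxy-4-(pivaloyloxy)phenyl]propanoyl}-1,3-oxazolidin-2-one | COc1cc(CCC(=O)N2[C@@H](C(C)C)COC2=O)ccc1OC(=O)C(C)(C)C | intermediate
5 | (4S,4'S)-3,3'-{(2R,3R)-2,3-bis[3-methoxy-4-(pivaloyloxy)benzyl]butanedioyl}bis(4-isopropyl-1,3-oxazolidin-2-one) | O=C(N1[C@@H](C(C)C)COC1=O)[C@H](Cc1ccc(OC(=O)C(C)(C)C)c(OC)c1)[C@@H](Cc1ccc(OC(=O)C(C)(C)C)c(OC)c1)C(=O)N1[C@@H](C(C)C)COC1=O | intermediate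
6 | (2R,3R)-2,3-bis(4-hydroxy-3-methoxybenzyl)butane-1,4-diol ((−)-secoisolariciresinol) | OC[C@H](Cc1ccc(O)c(OC)c1)[C@@H](Cc1ccc(O)c(OC)c1)CO | intermediate
7 | p-quinone methide of 6: 4-[(2R,3R)-3-(4-hydroxy-3-methoxybenzyl)-4-hydroxy-2-(hydroxymethyl)butylidene]-2-methoxycyclohexa-2,5-dien-1-one (exocyclic C=C geometry not fixed) | OC[C@H](C=C1C=CC(=O)C(OC)=C1)[C@@H](Cc1ccc(O)c(OC)c1)CO | intermediate
8 | (+)-lariciresinol, (2S,3R,4R)-2-(4-hydroxy-3-methoxyphenyl)-4-(4-hydroxy-3-methoxybenzyl)-3-(hydroxymethyl)tetrahydrofuran | COc1cc([C@H]2OC[C@H](Cc3ccc(O)c(OC)c3)[C@@H]2CO)ccc1O | intermediate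
9 | (E)-p-coumaric acid | O=C(O)/C=C/c1ccc(O)cc1 | starting material
10 | [(2S,3R,4R)-2-(4-hydroxy-3-methoxyphenyl)-4-(4-hydroxy-3-methoxybenzyl)tetrahydrofuran-3-yl]methyl (E)-3-(4-hydroxyphenyl)prop-2-enoate | COc1cc([C@H]2OC[C@H](Cc3ccc(O)c(OC)c3)[C@@H]2COC(=O)/C=C/c2ccc(O)cc2)ccc1O | intermediate
11 | ring-opened p-quinone methide of 10: (2R,3R)-3-(4-hydroxy-3-methoxybenzyl)-4-hydroxy-2-[(3-methoxy-4-oxocyclohexa-2,5-dien-1-ylidene)methyl]butyl (E)-3-(4-hydroxyphenyl)prop-2-enoate (reacts as its O-protonated form; exocyclic C=C geometry not fixed) | O=C(/C=C/c1ccc(O)cc1)OC[C@H](C=C1C=CC(=O)C(OC)=C1)[C@@H](Cc1ccc(O)c(OC)c1)CO | intermediate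
12 | [(1S,2R,3R)-7-hydroxy-1-(4-hydroxy-3-methoxyphenyl)-3-(hydroxymethyl)-6-methoxy-1,2,3,4-tetrahydronaphthalen-2-yl]methyl (E)-3-(4-hydroxyphenyl)prop-2-enoate | COc1cc([C@H]2c3cc(O)c(OC)cc3C[C@@H](CO)[C@@H]2COC(=O)/C=C/c2ccc(O)cc2)ccc1O | target

**Total step count:** 6. **Longest linear sequence:** 6 steps (1 → 12).

**Steps most likely to fail**

Step 4. The product still carries one p-hydroxybenzyl unit of the same kind, so a second dehydrogenation competes with the first and over-oxidation to the bis-ether limits conversion and selectivity together; oxidative side reactions of the free guaiacols are a further risk. Fallback: setting out from 6, the oxidation is driven to completion with DDQ (2.2 equiv, dioxane) to give (+)-pinoresinol F1, the twofold-symmetric end point at which no selectivity is required. One of its two equivalent benzylic C–O bonds is then cleaved by hydrogenolysis (H2, Pd/C, EtOAc/EtOH, stopped after one equivalent of hydrogen), which comes back to the route at 8; over-reduced material is 6 and is recycled.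

Step 5. The alkoxyphosphonium ion may alkylate a phenol instead of the carboxylate, or displacement at the β-branched primary carbon may be too slow and the activated alcohol is diverted to hydrazide by-products. Fallback: setting out from 8, exhaustive Steglich acylation (DCC, DMAP, CH2Cl2) with commercial (E)-4-acetoxycinnamic acid (3.5 equiv) should give the tris(4-acetoxycinnamate) F2, for which no chemoselectivity is needed. The two aryl cinnamates and three aryl acetates are then removed by aminolysis with pyrrolidine (CH2Cl2/MeOH, 0 °C), aryl esters being far better acyl donors than the alkyl cinnamate; this comes back to the route at 10.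

Step 6. The ester carbonyl may capture the C1 cation as a six-membered acyloxonium ion, or the acyl group may migrate to the liberated C3 hydroxymethyl group, and facial selectivity at C1 may be incomplete. Fallback: setting out from 8, the same acid isomerisation is run before the ester is in place (TFA, CH2Cl2), which should give (+)-isolariciresinol F3. The less hindered C3 hydroxymethyl group is then tritylated selectively (TrCl, pyridine, cat. DMAP; phenols give no stable trityl ethers) to the trityl ether F4. Mitsunobu esterification of the remaining alcohol with 9 (PPh3, DIAD, THF) gives the trityl ether p-coumarate F5, and detritylation (HCO2H, Et2O, rt) comes back to the route at the target 12.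

**Further compounds**
F1 | step 4 | (+)-pinoresinol, (1S,3aR,4S,6aR)-1,4-bis(4-hydroxy-3-methoxyphenyl)tetrahydro-1H,3H-furo[3,4-c]furan | COc1cc([C@H]2OC[C@H]3[C@@H]2CO[C@@H]3c2ccc(O)c(OC)c2)ccc1O
F2 | step 5 | lariciresinol tris[(E)-4-acetoxycinnamate] (both phenols and the primary alcohol acylated) | COc1cc([C@H]2OC[C@H](Cc3ccc(OC(=O)/C=C/c4ccc(OC(C)=O)cc4)c(OC)c3)[C@@H]2COC(=O)/C=C/c2ccc(OC(C)=O)cc2)ccc1OC(=O)/C=C/c1ccc(OC(C)=O)cc1
F3 | step 6 | (+)-isolariciresinol, (1S,2R,3R)-1-(4-hydroxy-3-methoxyphenyl)-2,3-bis(hydroxymethyl)-6-methoxy-1,2,3,4-tetrahydronaphthalen-7-ol | COc1cc([C@H]2c3cc(O)c(OC)cc3C[C@@H](CO)[C@@H]2CO)ccc1O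
F4 | step 6 | (+)-isolariciresinol trityl ether at the C3 hydroxymethyl group | COc1cc([C@H]2c3cc(O)c(OC)cc3C[C@@H](COC(c3ccccc3)(c3ccccc3)c3ccccc3)[C@@H]2CO)ccc1O
F5 | step 6 | C3-trityloxymethyl isolariciresinol C2-methyl (E)-p-coumarate | COc1cc([C@H]2c3cc(O)c(OC)cc3C[C@@H](COC(c3ccccc3)(c3ccccc3)c3ccccc3)[C@@H]2COC(=O)/C=C/c2ccc(O)cc2)ccc1O
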